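## Analysis of the target

- **Ring system.** Target 15 is a flavone. Benzo ring A (C4a, C5, C6, C7, C8, C8a) is fused to 4-pyranone ring C (O1, C2, C3, C4, C4a, C8a), and aryl ring B (C1'–C6') sits on C2.
- **Stereochemistry.** There is no stereocentre and no stereogenic double bond, so the whole difficulty lies in the substitution pattern.
- **Ring A.** It is hexasubstituted: C5, C6, C7 and C8 each carry OMe, C8a carries O1 and C4a carries the C4 carbonyl. No C–H is left on ring A, so classical entries must build the pattern by successive oxygenations of a lower phenol.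
- **The feature used here.** C5–C6–C7–C8 is a chain of four contiguous oxygen-bearing carbons, which is the C4O4 pattern of a squarate ester. The other two ring A atoms, C4a=C8a, are also the C5=C6 double bond of a monocyclic 4-pyranone.
- **Ring B.** It carries 2'-OH, 4'-OH and 5'-OMe, so two free phenols must be told apart from five methyl ethers.
- **Why no late demethylation.** The 5-OMe group, peri to C4=O, is the ether that Lewis acids cleave first.
- **Other sensitivities.** Ring B is an electron-rich 1,2,4-trioxygenated benzene, which electrophiles and oxidants attack before ring A. A free 2'-OH next to any ring-opened 1,3-diketone form could close ring C in the wrong direction, so it should be unveiled last and in neutral medium.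

## Retrosynthetic reasoning

**15 ⇒ 14.** The two O–benzyl bonds at O2' and O4' are cut. Benzyl ethers are the only handle that separates these oxygens from the five methyl ethers without acid or Lewis acid. The forward step must be a neutral hydrogenolysis that leaves C2=C3 and the 5-OMe group alone.

**14 ⇒ 13.** The O–CH3 bonds at O5 and O8 are cut, which gives the 5,8-hydroquinone 13. Both oxygens end as OMe, so they never have to be distinguished. The forward step is a double O-methylation, run before air can oxidise 13.

**13 ⇒ 10 (through 12 and 11).**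
- This is the strategic cut. The C4a–C5 bond is broken and C5 is reconnected to C8, so ring A contracts to the four-membered ring of cyclobutenone 10.
- The cut is made here because it removes the hexasubstituted benzene from the problem altogether.
- Its four oxygenated carbons arrive as one block with all four oxygens in place. The ring fusion atoms are supplied by a pyranone double bond.
- The forward reaction has to open 10 to ketene 11, close 11 onto the pyranone to give 12, and aromatise 12 to 13.

**10 ⇒ 7 + 8 (through 9).**
- The C8–C8a bond is cut.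
- Compound 8 has two equivalent carbonyl groups, so the addition has no regiochemical question on that side.
- On the pyranone side the bond is placed at the carbon next to O1 (pyranone C6). Two reasons support this. It is the position that a hindered lithium amide should deprotonate. The later closure then falls on pyranone C5, the nucleophilic carbon of the O1–C6=C5 enol ether.
- The forward step needs a site-selective lithiation of 7 to 9 and a clean 1,2-addition.

**7 ⇒ 5 (through 6).** The O1–C6 bond of the pyranone is cut and the C2 carbon is taken down one oxidation level. The forward step oxidises the benzylic carbinol of 5 to the 1,3-dione 6. The enol oxygen of 6 then displaces the vinylogous methoxy group.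

**5 ⇒ 2 + 3 (through 4).** The bond between the carbinol carbon (future C2) and the methylene (future C3) is cut. Ring B enters as an aldehyde, and all five pyranone carbons but one come from the four-carbon enone 3. The forward step is an aldol addition of the kinetic dienolate 4.

**2 ⇒ 1.** The two O–benzyl bonds are cut, which leads to the commercial aldehyde 1. This aldehyde already has the full ring B oxygenation pattern with the correct single methyl ether.

## Alternatives that were turned down

**Alternative 1: textbook route.**
- *Disconnection:* O1–C2 and C3–C4.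
- *Forward key step:* acetophenone A1 is O-aroylated with acid chloride A2. A Baker–Venkataraman rearrangement gives diketone A3, and acid cyclodehydration gives 14.
- *Reasons for rejection:*
  - Every step is reliable, but the disconnection does not touch the real problem. The hexasubstituted ring A is only passed on to A1.
  - A1 has to be assembled by a long linear series of acylation, oxidation and selective methylation steps on a phenol that has no free position left to guide them.
  - A2 also needs two more steps from 2.

**Alternative 2: late oxygenation of C8.**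
- *Disconnection:* the C8–O bond.
- *Forward key step:* the 5-hydroxy-6,7-dimethoxyflavone A4 is hydroxylated para to the 5-OH group by an Elbs persulfate oxidation, or by an anodic equivalent, to give 13.
- *Reasons for rejection:*
  - The reacting phenol is chelated to C4=O and sits on a ring deactivated by that carbonyl.
  - Ring B carries three donor oxygens and no acceptor in conjugation with its free positions. An electrophilic or one-electron oxidant therefore has its easiest target in the wrong ring.
  - A4 must itself be made by the full sequence of Alternative 1 from a pentasubstituted acetophenone, so the oxidation is added to a complete flavone synthesis rather than replacing part of it.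

**Alternative 3: Dötz benzannulation of ring A.**
- *Disconnection:* C4a–C5, C5–C6 and C7–C8.
- *Forward key step:* the pyranonyl methoxycarbene complex A5, (CO)5Cr=C(OMe)R, would be made from 9. It would take up alkyne A6 and one carbonyl ligand to give the 5-hydroxy-6,7,8-trimethoxyflavone A7.
- *Reasons for rejection:*
  - The ketene formed on the metal is simply the O-methyl analogue of 11, so the ring closure is the same as in the chosen route.
  - A6 is a doubly donor-substituted alkyne that polymerises readily and is not a storable reagent. Bulkier surrogates would add dealkylation and methylation steps.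
  - Making A5 needs a hard methylating agent in the presence of a pyranone carbonyl that is itself O-methylated to a pyrylium salt.
  - The metal is used in stoichiometric amount.
  - Compound 8 delivers the same six atoms as a stable solid.

Key step: step 5

Assumption: 1, 3 and 8 are taken as catalogue compounds. The stereocentres of 5, 10 and 12 are transient, so these compounds are handled as racemates.

## Route

Step 1
Reactants: 1 2,4-dihydroxy-5-methoxybenzaldehyde
Product: 2 2,4-bis(benzyloxy)-5-methoxybenzaldehyde
Conditions: BnBr (2.5 equiv), K2CO3, DMF, 60 °C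
Reagents that add atoms: benzyl bromide, BrCc1ccccc1
Why: Williamson ether synthesis. The 4-OH reacts readily and the chelated 2-OH follows with excess halide and gentle heating in a dipolar solvent; benzyl ethers tolerate every later step and come off without acid.

Step 2
Reactants: 2 2,4-bis(benzyloxy)-5-methoxybenzaldehyde; 3 (E)-4-methoxybut-3-en-2-one
Product: 5 (4E)-1-[2,4-bis(benzyloxy)-5-methoxyphenyl]-1-hydroxy-5-methoxypent-4-en-3-one (racemic), via lithium dienolate 4 (not isolated)
Conditions: LiN(SiMe3)2, THF, −78 °C; then 2, −78 °C; aq NH4Cl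
Reagents that add atoms: none
Why: Kinetic deprotonation of the methyl group of the vinylogous ester 3 gives the cross-conjugated dienolate 4, which undergoes a lithium aldol addition to the non-enolisable aldehyde 2. The new carbinol centre is formed without control and is erased in step 3.

Step 3
Reactants: 5 (4E)-1-[2,4-bis(benzyloxy)-5-methoxyphenyl]-1-hydroxy-5-methoxypent-4-en-3-one
Product: 7 2-[2,4-bis(benzyloxy)-5-methoxyphenyl]-4H-pyran-4-one, via methoxyenedione 6 (not isolated)
Conditions: IBX, EtOAc, 77 °C; filter, concentrate; then CF3CO2H, CH2Cl2, rt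
Reagents that add atoms: none
Why: IBX as a suspension in hot ethyl acetate is a known method for taking β-hydroxy ketones to 1,3-diones without attack on the activated methylene, and here the alcohol is also benzylic. Acid then triggers the known 4-pyranone closure of 5-methoxypent-4-ene-1,3-diones: the enol oxygen adds to the β-carbon and methanol is lost. Aryl benzyl ethers survive dilute trifluoroacetic acid at room temperature.

Step 4
Reactants: 7 2-[2,4-bis(benzyloxy)-5-methoxyphenyl]-4H-pyran-4-one; 8 dimethyl squarate (3,4-dimethoxycyclobut-3-ene-1,2-dione)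
Product: 10 4-{6-[2,4-bis(benzyloxy)-5-methoxyphenyl]-4-oxo-4H-pyran-2-yl}-4-hydroxy-2,3-dimethoxycyclobut-2-en-1-one (racemic), via 6-lithiopyranone 9 (not isolated)
Conditions: 2,2,6,6-tetramethylpiperidine, n-BuLi, THF, 0 °C; 7 added to the base at −78 °C; then 8, −78 °C; aq NH4Cl at −78 °C
Reagents that add atoms: none
Why: Hindered lithium amides deprotonate rings of the 4-pyranone type (chromones with free C2, 4-pyridones, 4-quinolones, uracils) at the sp2 C–H next to the ring heteroatom. In 7 this is C6–H, the only such position, and the non-nucleophilic amide avoids conjugate addition and ring opening. Organolithium reagents add 1,2 to one of the two equivalent carbonyl groups of squarate esters at −78 °C, which forms the C8–C8a bond; the new carbinol centre is racemic and is erased in step 5.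

Step 5
Reactants: 10 4-{6-[2,4-bis(benzyloxy)-5-methoxyphenyl]-4-oxo-4H-pyran-2-yl}-4-hydroxy-2,3-dimethoxycyclobut-2-en-1-one
Product: 14 2-[2,4-bis(benzyloxy)-5-methoxyphenyl]-5,6,7,8-tetramethoxy-4H-chromen-4-one, via dienylketene 11 (not isolated), via ring-closed dienone 12 (not isolated), via flavone hydroquinone 13 (not isolated)
Conditions: degassed toluene, 110 °C, Ar; concentrate; then Me2SO4 (excess), K2CO3, acetone, 56 °C, Ar
Reagents that add atoms: dimethyl sulfate, COS(=O)(=O)OC
Why: This is the Moore rearrangement (thermal ring expansion of 4-alkenyl- and 4-heteroaryl-4-hydroxycyclobutenones), and the closest known cases are the 4-(1-alkoxyalkenyl), 4-furyl and 4-aryl adducts of squarate esters. Heating breaks the strained C1–C4 bond of 10 in a conrotatory 4π electrocyclic opening; the donor OH at C4 rotates outward, as donors do in cyclobutene openings, so the pyranonyl group turns inward and ketene 11 forms with the (Z) geometry that holds the ketene carbon next to pyranone C5. Ring A is then closed by a disrotatory 6π electrocyclisation of the ketene C=C, the C(OMe)=C(OH) bond and the pyranone C5=C6 bond, which forms the C4a–C5 bond of 12 as a six-membered carbocycle, no other ring size being within reach. The closure is polarity-matched, because pyranone C5 is the nucleophilic carbon of the O1–C6=C5 enol ether and the ketene carbon is the electrophile, and it costs little, because a 4-pyranone is only weakly aromatic. Site selectivity is fixed by the substrate: the carbon that bears the four-membered ring has only one carbon neighbour, C5 with its hydrogen, and its other neighbour is O1. The C4a–H of 12 lies between two carbonyl groups and is lost at once by enolisation to hydroquinone 13, so the transient stereocentres of 10 and 12 vanish and no stereocontrol is needed. Both new oxygens (O5 and O8) end as OMe and need not be told apart, so 13 is methylated in the same flask under argon before air can oxidise it; the chelated 5-OH is the reason for excess reagent and reflux.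

Step 6
Reactants: 14 2-[2,4-bis(benzyloxy)-5-methoxyphenyl]-5,6,7,8-tetramethoxy-4H-chromen-4-one
Product: 15 2-(2,4-dihydroxy-5-methoxyphenyl)-5,6,7,8-tetramethoxy-4H-chromen-4-one (target)
Conditions: H2 (1 atm), Pd/C, EtOAc–MeOH, rt
Reagents that add atoms: none
Why: This is a catalytic hydrogenolysis of aryl benzyl ethers in neutral medium. The methyl ethers, including the labile 5-OMe, are inert, and the C2=C3 bond of a flavone is a hindered vinylogous ester that should take up hydrogen much more slowly than the benzylic C–O bonds are cleaved. The 2'-OH appears only when no ring-opened form is accessible.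

## Compound list

1 | 2,4-dihydroxy-5-methoxybenzaldehyde | COc1cc(C=O)c(O)cc1O | starting material
2 | 2,4-bis(benzyloxy)-5-methoxybenzaldehyde | COc1cc(C=O)c(OCc2ccccc2)cc1OCc1ccccc1 | intermediate
3 | (E)-4-methoxybut-3-en-2-one | CO/C=C/C(C)=O | starting material
4 | lithium (3E)-4-methoxybuta-1,3-dien-2-olate | [Li]OC(=C)/C=C/OC | intermediate
5 | (4E)-1-[2,4-bis(benzyloxy)-5-methoxyphenyl]-1-hydroxy-5-methoxypent-4-en-3-one (racemic) | COc1cc(C(O)CC(=O)/C=C/OC)c(OCc2ccccc2)cc1OCc1ccccc1 | intermediate
6 | (4E)-1-[2,4-bis(benzyloxy)-5-methoxyphenyl]-5-methoxypent-4-ene-1,3-dione | COc1cc(C(=O)CC(=O)/C=C/OC)c(OCc2ccccc2)cc1OCc1ccccc1 | intermediate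
7 | 2-[2,4-bis(benzyloxy)-5-methoxyphenyl]-4H-pyran-4-one | COc1cc(-c2cc(=O)cco2)c(OCc2ccccc2)cc1OCc1ccccc1 | intermediate
8 | dimethyl squarate (3,4-dimethoxycyclobut-3-ene-1,2-dione) | COC1=C(OC)C(=O)C1=O | starting material
9 | {6-[2,4-bis(benzyloxy)-5-methoxyphenyl]-4-oxo-4H-pyran-2-yl}lithium | [Li]c1cc(=O)cc(-c2cc(OC)c(OCc3ccccc3)cc2OCc2ccccc2)o1 | intermediate
10 | 4-{6-[2,4-bis(benzyloxy)-5-methoxyphenyl]-4-oxo-4H-pyran-2-yl}-4-hydroxy-2,3-dimethoxycyclobut-2-en-1-one (racemic) | COC1=C(OC)C(O)(c2cc(=O)cc(-c3cc(OC)c(OCc4ccccc4)cc3OCc3ccccc3)o2)C1=O | intermediate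
11 | (3Z)-4-{6-[2,4-bis(benzyloxy)-5-methoxyphenyl]-4-oxo-4H-pyran-2-yl}-4-hydroxy-2,3-dimethoxybuta-1,3-dien-1-one | O=C=C(OC)/C(OC)=C(O)\c1cc(=O)cc(-c2cc(OC)c(OCc3ccccc3)cc2OCc2ccccc2)o1 | intermediate
12 | 2-[2,4-bis(benzyloxy)-5-methoxyphenyl]-8-hydroxy-6,7-dimethoxy-4aH-chromene-4,5-dione (racemic) | COC1=C(OC)C(=O)C2C(=O)C=C(c3cc(OC)c(OCc4ccccc4)cc3OCc3ccccc3)OC2=C1O | intermediate
13 | 2-[2,4-bis(benzyloxy)-5-methoxyphenyl]-5,8-dihydroxy-6,7-dimethoxy-4H-chromen-4-one | COc1cc(-c2cc(=O)c3c(O)c(OC)c(OC)c(O)c3o2)c(OCc2ccccc2)cc1OCc1ccccc1 | intermediate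
14 | 2-[2,4-bis(benzyloxy)-5-methoxyphenyl]-5,6,7,8-tetramethoxy-4H-chromen-4-one | COc1cc(-c2cc(=O)c3c(OC)c(OC)c(OC)c(OC)c3o2)c(OCc2ccccc2)cc1OCc1ccccc1 | intermediate
15 | 2-(2,4-dihydroxy-5-methoxyphenyl)-5,6,7,8-tetramethoxy-4H-chromen-4-one | COc1cc(-c2cc(=O)c3c(OC)c(OC)c(OC)c(OC)c3o2)c(O)cc1O | target

## Step count and risk

Total step count: 6. Longest linear sequence: 6 steps (1 → 2 → 5 → 7 → 10 → 14 → 15); 3 and 8 are bought.

**Step 5 (key step).**
- *What may go wrong:* the ketene may be diverted before the 6π closure. If some of the hydroxyl group rotates inward, the ketene is trapped by its own OH as a lactone. If the closure onto the pyranone is slow, the ketene can dimerise or pick up adventitious nucleophiles. After the closure, traces of air can oxidise the hydroquinone stage, and the chelated 5-OH may be methylated incompletely.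
- *Fallback (from 2, back at 14):* the construction of ring A is given up and replaced by a Claisen–Schmidt condensation and oxidative cyclisation. Aldehyde 2 is condensed (KOH, EtOH) with acetophenone A1 to the chalcone (E)-3-[2,4-bis(benzyloxy)-5-methoxyphenyl]-1-(2-hydroxy-3,4,5,6-tetramethoxyphenyl)prop-2-en-1-one F1. F1 is then cyclised and dehydrogenated with catalytic I2 in DMSO at 130 °C to 14. The price is the long preparation of A1.

**Step 4.**
- *What may go wrong:* site selectivity in the lithiation may be lost, because the carbonyl oxygen can guide the base to C3–H or C5–H. The lithiated pyranone may also add to pyranone that has not yet been deprotonated, since the ring is a good conjugate acceptor.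
- *Fallback (from 3 and 2, back at 13):* the site of metalation is fixed with a halogen, and the rings are joined through the other pyranone carbon.
  - Electrophilic iodination of 3 at its enol-ether carbon (NIS, CH2Cl2) should give (Z)-3-iodo-4-methoxybut-3-en-2-one F2.
  - Aldol addition of F2 to 2 under the conditions of step 2 gives (4Z)-1-[2,4-bis(benzyloxy)-5-methoxyphenyl]-1-hydroxy-4-iodo-5-methoxypent-4-en-3-one F3.
  - IBX takes F3 to (4Z)-1-[2,4-bis(benzyloxy)-5-methoxyphenyl]-4-iodo-5-methoxypent-4-ene-1,3-dione F4.
  - Trifluoroacetic acid closes F4 to 2-[2,4-bis(benzyloxy)-5-methoxyphenyl]-5-iodo-4H-pyran-4-one F5.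
  - Iodine–magnesium exchange (i-PrMgCl·LiCl, THF, −40 °C), of the kind known for α-iodo-β-alkoxy enoates and 5-iodouracils, gives {6-[2,4-bis(benzyloxy)-5-methoxyphenyl]-4-oxo-4H-pyran-3-yl}magnesium chloride F6.
  - F6 adds to 8 to give 4-{6-[2,4-bis(benzyloxy)-5-methoxyphenyl]-4-oxo-4H-pyran-3-yl}-4-hydroxy-2,3-dimethoxycyclobut-2-en-1-one F7.
  - Thermolysis as in step 5 opens F7 to (3Z)-4-{6-[2,4-bis(benzyloxy)-5-methoxyphenyl]-4-oxo-4H-pyran-3-yl}-4-hydroxy-2,3-dimethoxybuta-1,3-dien-1-one F8.
  - F8 closes onto pyranone C6 to 2-[2,4-bis(benzyloxy)-5-methoxyphenyl]-5-hydroxy-6,7-dimethoxy-8aH-chromene-4,8-dione F9, which enolises to the same hydroquinone 13.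
  - The two routes converge because 8 delivers the same four carbons whichever end of the C4a=C8a bond is attached first.

**Step 3.**
- *What may go wrong:* further oxidation at the doubly activated methylene, loss of water from the aldol before it is oxidised, and slow acidolysis of the electron-rich benzyl ethers during the closure.
- *Fallback (from 5, back at 7):* the ring is closed first and the oxidation level is adjusted afterwards. Trifluoroacetic acid converts 5, by addition of the hydroxyl group to the enone and loss of methanol, into racemic 2-[2,4-bis(benzyloxy)-5-methoxyphenyl]-2,3-dihydro-4H-pyran-4-one F10. F10 is dehydrogenated with DDQ (dioxane, 100 °C) in the way flavanones are taken to flavones, which gives 7.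

**Step 6.**
- *What may go wrong:* saturation of the C2=C3 bond if the second, more hindered benzyl ether is cleaved slowly and the reaction has to be forced.
- *Fallback (from 14, back at 15):* the reductive cleavage is replaced by an acidolytic one. BCl3 with pentamethylbenzene as cation scavenger in CH2Cl2 at −78 °C takes the benzyl groups off as stabilised cations. At this temperature the chelation-assisted loss of the 5-OMe group should still be slow. This fallback makes no new compound.

## Further compounds

F1 | step 5 | (E)-3-[2,4-bis(benzyloxy)-5-methoxyphenyl]-1-(2-hydroxy-3,4,5,6-tetramethoxyphenyl)prop-2-en-1-one | COc1cc(/C=C/C(=O)c2c(O)c(OC)c(OC)c(OC)c2OC)c(OCc2ccccc2)cc1OCc1ccccc1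
F2 | step 4 | (Z)-3-iodo-4-methoxybut-3-en-2-one | CO/C=C(\I)C(C)=O
F3 | step 4 | (4Z)-1-[2,4-bis(benzyloxy)-5-methoxyphenyl]-1-hydroxy-4-iodo-5-methoxypent-4-en-3-one (racemic) | COc1cc(C(O)CC(=O)/C(I)=C/OC)c(OCc2ccccc2)cc1OCc1ccccc1
F4 | step 4 | (4Z)-1-[2,4-bis(benzyloxy)-5-methoxyphenyl]-4-iodo-5-methoxypent-4-ene-1,3-dione | COc1cc(C(=O)CC(=O)/C(I)=C/OC)c(OCc2ccccc2)cc1OCc1ccccc1
F5 | step 4 | 2-[2,4-bis(benzyloxy)-5-methoxyphenyl]-5-iodo-4H-pyran-4-one | COc1cc(-c2cc(=O)c(I)co2)c(OCc2ccccc2)cc1OCc1ccccc1
F6 | step 4 | {6-[2,4-bis(benzyloxy)-5-methoxyphenyl]-4-oxo-4H-pyran-3-yl}magnesium chloride | Cl[Mg]c1coc(-c2cc(OC)c(OCc3ccccc3)cc2OCc2ccccc2)cc1=O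
F7 | step 4 | 4-{6-[2,4-bis(benzyloxy)-5-methoxyphenyl]-4-oxo-4H-pyran-3-yl}-4-hydroxy-2,3-dimethoxycyclobut-2-en-1-one (racemic) | COC1=C(OC)C(O)(c2coc(-c3cc(OC)c(OCc4ccccc4)cc3OCc3ccccc3)cc2=O)C1=O
F8 | step 4 | (3Z)-4-{6-[2,4-bis(benzyloxy)-5-methoxyphenyl]-4-oxo-4H-pyran-3-yl}-4-hydroxy-2,3-dimethoxybuta-1,3-dien-1-one | O=C=C(OC)/C(OC)=C(O)\c1coc(-c2cc(OC)c(OCc3ccccc3)cc2OCc2ccccc2)cc1=O
F9 | step 4 | 2-[2,4-bis(benzyloxy)-5-methoxyphenyl]-5-hydroxy-6,7-dimethoxy-8aH-chromene-4,8-dione (racemic) | COC1=C(OC)C(=O)C2OC(c3cc(OC)c(OCc4ccccc4)cc3OCc3ccccc3)=CC(=O)C2=C1O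
F10 | step 3 | 2-[2,4-bis(benzyloxy)-5-methoxyphenyl]-2,3-dihydro-4H-pyran-4-one (racemic) | COc1cc(C2CC(=O)C=CO2)c(OCc2ccccc2)cc1OCc1ccccc1
F0 | step 6 | none | none
A1 | alternative 1 | 1-(2-hydroxy-3,4,5,6-tetramethoxyphenyl)ethan-1-one | CC(=O)c1c(O)c(OC)c(OC)c(OC)c1OC
A2 | alternative 1 | 2,4-bis(benzyloxy)-5-methoxybenzoyl chloride | COc1cc(C(Cl)=O)c(OCc2ccccc2)cc1OCc1ccccc1
A3 | alternative 1 | 1-[2,4-bis(benzyloxy)-5-methoxyphenyl]-3-(2-hydroxy-3,4,5,6-tetramethoxyphenyl)propane-1,3-dione | COc1cc(C(=O)CC(=O)c2c(O)c(OC)c(OC)c(OC)c2OC)c(OCc2ccccc2)cc1OCc1ccccc1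
A4 | alternative 2 | 2-[2,4-bis(benzyloxy)-5-methoxyphenyl]-5-hydroxy-6,7-dimethoxy-4H-chromen-4-one | COc1cc(-c2cc(=O)c3c(O)c(OC)c(OC)cc3o2)c(OCc2ccccc2)cc1OCc1ccccc1
A5 | alternative 3 | pentacarbonyl[{6-[2,4-bis(benzyloxy)-5-methoxyphenyl]-4-oxo-4H-pyran-2-yl}(methoxy)methylidene]chromium | COC(=[Cr](=C=O)(=C=O)(=C=O)(=C=O)=C=O)c1cc(=O)cc(-c2cc(OC)c(OCc3ccccc3)cc2OCc2ccccc2)o1
A6 | alternative 3 | dimethoxyethyne | COC#COC
A7 | alternative 3 | 2-[2,4-bis(benzyloxy)-5-methoxyphenyl]-5-hydroxy-6,7,8-trimethoxy-4H-chromen-4-one | COc1cc(-c2cc(=O)c3c(O)c(OC)c(OC)c(OC)c3o2)c(OCc2ccccc2)cc1OCc1ccccc1
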